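**Retrosynthetic overview**
1. Ring letters: A is the para-bridged aryloxy ring, B the 1,2,3-substituted phenol ring, C the meta-bridged ring, D the 1,2,4-substituted phenol ring. The chain A–CH2CH2–B–O–C–CH2CH2–D–O–A makes one 18-membered ring, the only ring the route has to form, and it is formed last.
2. Enabling feature: the ether oxygen on ring A is the oxygen of a para-alkylphenol. The ring D carbon it binds is ortho to the free ring D hydroxyl and meta to the bridge, and ring D is a second para-alkylphenol. This O–C(ortho) link between two para-alkylphenols is the mark of an oxidative phenol coupling.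
3. Key disconnection: that O–C bond is opened to an acyclic bis(bibenzyl) diphenol with Br on both ortho carbons of ring D and Cl on both ortho carbons of ring A. Oxidation of ring D, ipso attack by the ring A oxygen and loss of one bromide close the macrocycle.
4. The halogens are temporary. They block C–C coupling, set the direction and supply the leaving group, and the remaining three leave with the ring B benzyl group in the final hydrogenolysis.
5. The open chain comes from five small arenes by two Sonogashira couplings, one SNAr (B–O–C ether), one Ohira–Bestmann homologation and one diimide reduction, with no protecting group on rings A and D.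

Key step: step 9

Remark: the target has no stereocentre. The one sp3 centre each of 13 and 14 is transient and racemic, so their SMILES carry no stereo descriptor.

Step 1
Reactants: 1 2,6-dibromophenol
Product: 2 2,6-dibromo-4-iodophenol
Conditions: NIS, TsOH·H2O (cat.), MeCN, rt
Reagents that add atoms: N-iodosuccinimide, O=C1CCC(=O)N1I
Why: Electrophilic aromatic iodination of a phenol whose two ortho positions are blocked by bromine, so only the para carbon can react.

Step 2
Reactants: 2 2,6-dibromo-4-iodophenol; 3 3-ethynylphenol
Product: 4 2,6-dibromo-4-[(3-hydroxyphenyl)ethynyl]phenol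
Conditions: PdCl2(PPh3)2 (2 mol %), CuI (4 mol %), Et3N, THF, rt, Ar
Reagents that add atoms: none
Why: Sonogashira coupling, which tolerates free phenols and in which zerovalent palladium inserts into the C–I bond at room temperature well before the two flanked C–Br bonds.

Step 3
Reactants: 5 2-fluoro-3-hydroxybenzaldehyde
Product: 6 3-(benzyloxy)-2-fluorobenzaldehyde
Conditions: BnBr, K2CO3, DMF, rt
Reagents that add atoms: benzyl bromide, BrCc1ccccc1
Why: Williamson ether synthesis on the only acidic site; the benzyl group masks the ring B hydroxyl against the oxidant of step 9 and falls in the last step.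

Step 4
Reactants: 4 2,6-dibromo-4-[(3-hydroxyphenyl)ethynyl]phenol; 6 3-(benzyloxy)-2-fluorobenzaldehyde
Product: 7 3-(benzyloxy)-2-{3-[(3,5-dibromo-4-hydroxyphenyl)ethynyl]phenoxy}benzaldehyde
Conditions: K2CO3 (2.5 equiv), DMF, 110 °C; dilute HCl work-up
Reagents that add atoms: none
Why: Nucleophilic aromatic substitution (addition–elimination) at the fluoride activated by the ortho formyl group; of the two phenoxides of 4 only the unhindered, more basic ring C phenoxide should attack, because the 2,6-dibromophenoxide is far less basic and shielded by two bromines.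

Step 5
Reactants: 7 3-(benzyloxy)-2-{3-[(3,5-dibromo-4-hydroxyphenyl)ethynyl]phenoxy}benzaldehyde
Product: 8 4-({3-[2-(benzyloxy)-6-ethynylphenoxy]phenyl}ethynyl)-2,6-dibromophenol
Conditions: dimethyl (1-diazo-2-oxopropyl)phosphonate, K2CO3 (3 equiv), MeOH, rt
Reagents that add atoms: dimethyl (1-diazo-2-oxopropyl)phosphonate, CC(=O)C(=[N+]=[N-])P(=O)(OC)OC
Why: Ohira–Bestmann variant of the Seyferth–Gilbert homologation, a mild one-carbon aldehyde-to-alkyne conversion that leaves the internal alkyne, the aryl bromides and the benzyl ether alone, the phenol only consuming base.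

Step 6
Reactants: 9 2,6-dichlorophenol
Product: 10 2,6-dichloro-4-iodophenol
Conditions: NIS, TsOH·H2O (cat.), MeCN, rt
Reagents that add atoms: N-iodosuccinimide, O=C1CCC(=O)N1I
Why: Electrophilic aromatic iodination directed to the only free activated position, para to the hydroxyl.

Step 7
Reactants: 8 4-({3-[2-(benzyloxy)-6-ethynylphenoxy]phenyl}ethynyl)-2,6-dibromophenol; 10 2,6-dichloro-4-iodophenol
Product: 11 diyne diphenol, 4-({3-(benzyloxy)-2-[3-((3,5-dibromo-4-hydroxyphenyl)ethynyl)phenoxy]phenyl}ethynyl)-2,6-dichlorophenol
Conditions: PdCl2(PPh3)2 (3 mol %), CuI (5 mol %), Et3N, THF, rt to 40 °C, Ar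
Reagents that add atoms: none
Why: Sonogashira coupling, chemoselective for the aryl iodide of 10 over the electron-rich, doubly flanked C–Br bonds of ring D and the C–Cl bonds of ring A.

Step 8
Reactants: 11 diyne diphenol
Product: 12 open bis(bibenzyl) diphenol, 4-(2-{3-(benzyloxy)-2-[3-(2-(3,5-dibromo-4-hydroxyphenyl)ethyl)phenoxy]phenyl}ethyl)-2,6-dichlorophenol
Conditions: TsNHNH2 (large excess, in portions), NaOAc, DME–H2O, reflux
Reagents that add atoms: none
Why: Diimide reduction (concerted syn transfer of H2 to C–C multiple bonds), which saturates both diarylalkynes by way of the stilbenes but leaves the C–Br, C–Cl and O-benzyl bonds that a palladium-catalysed hydrogenation would cleave.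

Step 9
Reactants: 12 open bis(bibenzyl) diphenol
Product: 14 macrocyclic para-quinol methyl ether, via ortho-dienone 13 (not isolated)
Conditions: Tl(NO3)3·3H2O (2 equiv), MeOH–THF, ca. 1 mM in 12, −10 to 0 °C
Reagents that add atoms: methanol, CO
Why: Trivalent thallium removes two electrons from the more easily oxidised 2,6-dibromophenol of ring D, and the phenoxenium-type species is captured at one of its two equivalent bromine-bearing ortho carbons by the hydroxyl oxygen of the 2,6-dichlorophenol of ring A to give ortho-dienone 13; methanol then adds to the para carbon with allylic (SN2') expulsion of bromide, which locks the new C–O bond in the cross-conjugated para-quinol methyl ether 14, a compound with no free phenol left for excess oxidant to attack. The closest known reaction type is the Tl(NO3)3-mediated oxidative coupling of o,o'-dihalogenated para-substituted phenols to diaryl ethers, which has closed macrocyclic diaryl ethers of the isodityrosine, bastadin and vancomycin-model classes. One ring is closed, the 18-membered macrocycle, by end-to-end attack of oxygen on carbon under high dilution, and the sp3 carbon that ring D gains in 13 and 14 puts a bend into the chain that should ease the closure. The sp3 carbons of 13 and 14 arise without control as racemates, which does not matter because step 10 flattens ring D again and the target has no stereocentre. The step needs direction (ring A oxygen onto ring D, not the reverse), secured by bromine against chlorine (lower oxidation potential and better leaving group on ring D); it needs C–O instead of C–C coupling, secured by halogen on all four ortho carbons and the bridges on both para carbons; and it needs rings B and C untouched, secured by the benzyl ether on ring B and the absence of any other free hydroxyl. In one operation the step forms the second diaryl ether, closes the macrocycle and sets the catechol monoether pattern of ring D from a plain para-substituted phenol.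

Step 10
Reactants: 14 macrocyclic para-quinol methyl ether
Product: 15 bromo-dichloro-O-benzylmarchantin C
Conditions: Zn dust, AcOH–THF, rt
Reagents that add atoms: none
Why: Reductive aromatisation of a para-quinol ether by a dissolving metal, in which two electrons from zinc expel methoxide from the sp3 carbon and restore the ring D phenol, erasing the stereocentre of 14.

Step 11
Reactants: 15 bromo-dichloro-O-benzylmarchantin C
Product: 16 marchantin C
Conditions: H2 (1 atm), Pd/C (10 %), NaOAc (4 equiv), MeOH–EtOAc, rt
Reagents that add atoms: none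
Why: Catalytic hydrogenolysis, which with NaOAc as acid scavenger cleaves the benzyl ether, the one C–Br bond and the two C–Cl bonds in a single operation and leaves the diaryl ethers and arenes intact.

**Compound list**
1 | 2,6-dibromophenol | Oc1c(Br)cccc1Br | starting material
2 | 2,6-dibromo-4-iodophenol | Oc1c(Br)cc(I)cc1Br | intermediate
3 | 3-ethynylphenol | C#Cc1cccc(O)c1 | starting material
4 | 2,6-dibromo-4-[(3-hydroxyphenyl)ethynyl]phenol (rings C and D) | Oc1cccc(C#Cc2cc(Br)c(O)c(Br)c2)c1 | intermediate
5 | 2-fluoro-3-hydroxybenzaldehyde | O=Cc1cccc(O)c1F | starting material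
6 | 3-(benzyloxy)-2-fluorobenzaldehyde | O=Cc1cccc(OCc2ccccc2)c1F | intermediate
7 | 3-(benzyloxy)-2-{3-[(3,5-dibromo-4-hydroxyphenyl)ethynyl]phenoxy}benzaldehyde | O=Cc1cccc(OCc2ccccc2)c1Oc1cccc(C#Cc2cc(Br)c(O)c(Br)c2)c1 | intermediate
8 | 4-({3-[2-(benzyloxy)-6-ethynylphenoxy]phenyl}ethynyl)-2,6-dibromophenol | C#Cc1cccc(OCc2ccccc2)c1Oc1cccc(C#Cc2cc(Br)c(O)c(Br)c2)c1 | intermediate
9 | 2,6-dichlorophenol | Oc1c(Cl)cccc1Cl | starting material
10 | 2,6-dichloro-4-iodophenol | Oc1c(Cl)cc(I)cc1Cl | intermediate
11 | diyne diphenol, 4-({3-(benzyloxy)-2-[3-((3,5-dibromo-4-hydroxyphenyl)ethynyl)phenoxy]phenyl}ethynyl)-2,6-dichlorophenol | Oc1c(Cl)cc(cc1Cl)C#Cc1cccc(OCc2ccccc2)c1Oc1cccc(C#Cc2cc(Br)c(O)c(Br)c2)c1 | intermediate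
12 | open bis(bibenzyl) diphenol, 4-(2-{3-(benzyloxy)-2-[3-(2-(3,5-dibromo-4-hydroxyphenyl)ethyl)phenoxy]phenyl}ethyl)-2,6-dichlorophenol | Oc1c(Cl)cc(cc1Cl)CCc1cccc(OCc2ccccc2)c1Oc1cccc(CCc2cc(Br)c(O)c(Br)c2)c1 | intermediate
13 | ortho-dienone macrocycle: ring D is a cyclohexa-2,4-dienone whose sp3 carbon next to C=O bears Br and the ring A oxygen, the other carbon next to C=O bears Br; racemic, not isolated | O=C1C(Br)=CC2=CC1(Br)Oc1c(Cl)cc(cc1Cl)CCc1cccc(OCc3ccccc3)c1Oc1cccc(c1)CC2 | intermediate
14 | para-quinol methyl ether macrocycle: ring D is a 4-methoxycyclohexa-2,5-dienone with the ring A oxygen on C-2, OMe and the bridge to ring C on C-4, Br on C-6; racemic | O=C1C(Br)=CC2(OC)C=C1Oc1c(Cl)cc(cc1Cl)CCc1cccc(OCc3ccccc3)c1Oc1cccc(c1)CC2 | intermediate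
15 | bromo-dichloro-O-benzylmarchantin C (Br ortho to the ring D hydroxyl, Cl on both ring A carbons next to the ether oxygen, benzyl on the ring B oxygen) | Oc1c(Br)cc2cc1Oc1c(Cl)cc(cc1Cl)CCc1cccc(OCc3ccccc3)c1Oc1cccc(c1)CC2 | intermediate
16 | marchantin C | Oc1ccc2cc1Oc1ccc(cc1)CCc1cccc(O)c1Oc1cccc(c1)CC2 | target

Total step count: 11
Longest linear sequence: 9 steps (1, 2, 4, 5, 7, 8, 9, 10, 11)

**Steps most likely to fail**

**Step 9.**
- What may go wrong: oxidised ring D may be trapped by methanol at its para carbon, or may lose a benzylic proton, before the distant ring A oxygen arrives. Intermolecular coupling may outrun ring closure, or the closure may run in the reverse direction.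
- Fallback: a copper-catalysed intramolecular Ullmann ether synthesis. It needs no oxidation, and its direction is fixed because only ring D carries C–Br bonds and only ring A a free hydroxyl.
- Route: it sets out from 8. Benzylation of the ring D phenol (BnBr, K2CO3, DMF) should give the dibenzyl ether F1. Sonogashira coupling with bought 4-iodophenol (Oc1ccc(I)cc1) under the conditions of step 7 should give the diyne monophenol F2. Diimide reduction as in step 8 should give the open bis(bibenzyl) monophenol F3. Slow addition of F3 to CuI, N,N-dimethylglycine and Cs2CO3 in dioxane at 100 °C should close the same O–C bond at either of the two equivalent bromides to give the bromo di-O-benzyl macrocycle F4. Hydrogenolysis (H2, Pd/C, NaOAc) removes the bromine and both benzyl groups, and the fallback comes back to the route at 16.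

**Step 8.**
- What may go wrong: the reduction may stall at the stilbene stage, because four equivalents of hydrogen must be delivered to two hindered diarylalkynes. Prolonged heating may cause slow loss of halogen.
- Fallback: the bridges are made saturated from the start by B-alkyl Suzuki–Miyaura coupling, so nothing has to be reduced.
- Route: it sets out from 2. Bought 3-vinylphenol (C=Cc1cccc(O)c1) is hydroborated with 9-BBN-H (one extra equivalent for the phenol) to the primary alkylborane F5. This is coupled in the same flask with 2 (PdCl2(dppf), aqueous K3PO4, THF–DMF, rt to 40 °C, C–I before C–Br) to give the ring C–ring D bibenzyl diphenol F6. SNAr with 6 as in step 4 should give the saturated aldehyde F7. Wittig methylenation (Ph3P=CH2, excess, THF) should give the styrene F8. Hydroboration with 9-BBN-H gives the alkylborane F9, and coupling with 10 under the same conditions brings the fallback back to the route at 12.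

**Step 4.**
- What may go wrong: the two phenoxides of 4 may compete for the fluoride, and substitution at a C–F bond flanked on both sides may be slow enough for the aldehyde to degrade.
- Fallback: the order of bond formation is changed so that the ether is made while only one phenol is present.
- Route: it sets out from 6. SNAr with 3 (K2CO3, DMF, 100 °C) should give the ethynyl diaryl ether aldehyde F10. Sonogashira coupling of F10 with 2 under the conditions of step 2 brings the fallback back to the route at 7.

**Further compounds**
F1 | step 9 | 2-(benzyloxy)-5-({3-[2-(benzyloxy)-6-ethynylphenoxy]phenyl}ethynyl)-1,3-dibromobenzene | C#Cc1cccc(OCc2ccccc2)c1Oc1cccc(C#Cc2cc(Br)c(OCc3ccccc3)c(Br)c2)c1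
F2 | step 9 | 4-({3-(benzyloxy)-2-[3-((4-(benzyloxy)-3,5-dibromophenyl)ethynyl)phenoxy]phenyl}ethynyl)phenol | Oc1ccc(cc1)C#Cc1cccc(OCc2ccccc2)c1Oc1cccc(C#Cc2cc(Br)c(OCc3ccccc3)c(Br)c2)c1
F3 | step 9 | 4-(2-{3-(benzyloxy)-2-[3-(2-(4-(benzyloxy)-3,5-dibromophenyl)ethyl)phenoxy]phenyl}ethyl)phenol | Oc1ccc(cc1)CCc1cccc(OCc2ccccc2)c1Oc1cccc(CCc2cc(Br)c(OCc3ccccc3)c(Br)c2)c1
F4 | step 9 | bromo-di-O-benzylmarchantin C (Br ortho to the ring D benzyloxy group) | Brc1cc2cc(c1OCc1ccccc1)Oc1ccc(cc1)CCc1cccc(OCc3ccccc3)c1Oc1cccc(c1)CC2
F5 | step 8 | 3-[2-(9-borabicyclo[3.3.1]nonan-9-yl)ethyl]phenol (drawn with the phenol free) | Oc1cccc(CCB2C3CCCC2CCC3)c1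
F6 | step 8 | 2,6-dibromo-4-[2-(3-hydroxyphenyl)ethyl]phenol | Oc1cccc(CCc2cc(Br)c(O)c(Br)c2)c1
F7 | step 8 | 3-(benzyloxy)-2-{3-[2-(3,5-dibromo-4-hydroxyphenyl)ethyl]phenoxy}benzaldehyde | O=Cc1cccc(OCc2ccccc2)c1Oc1cccc(CCc2cc(Br)c(O)c(Br)c2)c1
F8 | step 8 | 4-(2-{3-[2-(benzyloxy)-6-vinylphenoxy]phenyl}ethyl)-2,6-dibromophenol | C=Cc1cccc(OCc2ccccc2)c1Oc1cccc(CCc2cc(Br)c(O)c(Br)c2)c1
F9 | step 8 | 9-BBN adduct of F8, boron on the terminal carbon (drawn with the phenol free) | Oc1c(Br)cc(CCc2cccc(Oc3c(CCB4C5CCCC4CCC5)cccc3OCc3ccccc3)c2)cc1Br
F10 | step 4 | 3-(benzyloxy)-2-(3-ethynylphenoxy)benzaldehyde | O=Cc1cccc(OCc2ccccc2)c1Oc1cccc(C#C)c1
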